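**Strategy.** Ring A is cut across C1–C2, C2–C3, C4–C5 and C5–C6, so that C1 and C6 come from an aryl ynol ether already carrying ring B on oxygen, and C2–C5 from a chiral diazo enone. One photochemical Wolff/[2+2]/4π/6π cascade then assembles the benzene ring, the hindered diaryl ether and the C2 phenol regioselectively. It exploits the resorcinol pattern of ring A: oxygens on C2 and C6, the carboxyl carbon C1 between them, the side chain on C3 next to C2–O, and C4/C5 unsubstituted. The precursors are an (S)-γ-silyloxy α′-diazo enone from (S)-3-hydroxy-γ-butyrolactone and a ring B aryloxy alkyne with a PMB-protected carbinol.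

Key step: step 15

**Remarks on the chemistry**
- Numbering: ring A carries CO2H on C1, OMe on C2, the side chain on C3 and the aryloxy group on C6. Ring B carries the ether oxygen on B1, OH on B2, CH3 on B4 and CH2OH on B6.
- Abbreviations: TBS = tert-butyldimethylsilyl, TES = triethylsilyl, PMB = 4-methoxybenzyl. SC = (1S)-1-(TBS-oxy)-3-methyl-3-(TES-oxy)butyl. ArB = 2-(allyloxy)-6-[(TBS-oxy)methyl]-4-methylphenyl.
- The stereocentre is read as S. It is bought as (S)-3-hydroxy-γ-butyrolactone, the lactone made from L-malic acid, and never becomes a reacting centre.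
- Assumption: an aryloxy alkyne adds to a vinylketene with the same orientation as alkoxy and siloxy alkynes.
- Design points: the B2 oxygen is carried as an allyl ether, because a silyl ether there would migrate to the neighbouring B1 phenoxide needed for the vinylation. The [2+2] adduct is a 4-vinylcyclobut-2-enone. The tertiary hydroxyl is masked so that it cannot add to the ketenes. Light of 365 nm is used so that only the diazo ketone absorbs.

## Fragment 1: diazo enone

**Step 1**
Reactants: 1 (S)-3-hydroxy-γ-butyrolactone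
Product: 2 (S)-3-(tert-butyldimethylsilyloxy)-γ-butyrolactone
Conditions: TBSCl, imidazole, DMF, 0 °C → rt
Reagents that add atoms: tert-butyldimethylsilyl chloride, CC(C)(C)[Si](C)(C)Cl
Why: Imidazole-mediated silylation of a secondary alcohol; the base is too weak to cause β-elimination of the lactone and the stereocentre is not touched.

**Step 2**
Reactants: 2 (S)-3-(tert-butyldimethylsilyloxy)-γ-butyrolactone
Product: 3 (2S)-2-(tert-butyldimethylsilyloxy)-4-methylpentane-1,4-diol
Conditions: MeMgBr (3 equiv), THF, −78 → 0 °C; sat. aq NH4Cl, 0 °C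
Reagents that add atoms: methylmagnesium bromide, C[Mg]Br
Why: Double Grignard addition to the lactone carbonyl builds the tertiary carbinol and releases the primary alcohol; the covalent bromomagnesium alkoxides, kept cold and quenched cold, should not pass the silyl group to the neighbouring oxygen.

**Step 3**
Reactants: 3 (2S)-2-(tert-butyldimethylsilyloxy)-4-methylpentane-1,4-diol
Product: 4 (2S)-2-(tert-butyldimethylsilyloxy)-4-methyl-1,4-bis(triethylsilyloxy)pentane
Conditions: TESOTf (2.5 equiv), 2,6-lutidine, CH2Cl2, −78 → 0 °C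
Reagents that add atoms: triethylsilyl trifluoromethanesulfonate, CC[Si](CC)(CC)OS(=O)(=O)C(F)(F)F
Why: Silyl triflate silylation covers both the primary and the hindered tertiary hydroxyl; the primary TES ether is deliberately the weakest link for step 4.

**Step 4**
Reactants: 4 (2S)-2-(tert-butyldimethylsilyloxy)-4-methyl-1,4-bis(triethylsilyloxy)pentane
Product: 5 (2S)-2-(tert-butyldimethylsilyloxy)-4-methyl-4-(triethylsilyloxy)pentanal
Conditions: (COCl)2, DMSO, CH2Cl2, −78 → −30 °C; Et3N, −78 → 0 °C
Reagents that add atoms: none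
Why: Under Swern oxidation conditions the chlorosulfonium salt cleaves a primary TES ether and oxidizes it in the same flask, while the tertiary TES and secondary TBS ethers stay; the low temperature protects the α-silyloxy aldehyde from epimerization.

**Step 5**
Reactants: 5 (2S)-2-(tert-butyldimethylsilyloxy)-4-methyl-4-(triethylsilyloxy)pentanal
Product: 6 (3E,5S)-5-(tert-butyldimethylsilyloxy)-7-methyl-7-(triethylsilyloxy)oct-3-en-2-one
Conditions: Ph3P=CHC(O)CH3, CH2Cl2, rt → 40 °C
Reagents that add atoms: 1-(triphenylphosphoranylidene)propan-2-one, CC(=O)C=P(c1ccccc1)(c1ccccc1)c1ccccc1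
Why: Wittig olefination with a stabilized ylide should give the E enone under neutral conditions that leave the adjacent stereocentre alone.

**Step 6**
Reactants: 6 (3E,5S)-5-(tert-butyldimethylsilyloxy)-7-methyl-7-(triethylsilyloxy)oct-3-en-2-one
Product: 8 (3E,5S)-5-(tert-butyldimethylsilyloxy)-1-diazo-7-methyl-7-(triethylsilyloxy)oct-3-en-2-one, via trifluoroacetyl diketone 7 (not isolated)
Conditions: LiN(SiMe3)2, THF, −78 °C; CF3CO2CH2CF3, −78 °C; then MsN3, Et3N, H2O, MeCN, rt
Reagents that add atoms: methanesulfonyl azide, CS(=O)(=O)N=[N+]=[N-]; 2,2,2-trifluoroethyl trifluoroacetate, O=C(OCC(F)(F)F)C(F)(F)F (its atoms stay only in 7)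
Why: Detrifluoroacetylative diazo transfer (Regitz type): the kinetic methyl enolate is trifluoroacetylated, and the activated diketone takes the diazo group from the sulfonyl azide with loss of the trifluoroacetyl group; the stereocentre is not involved.

## Fragment 2: ring B ynol ether

**Step 7**
Reactants: 9 2-methoxy-4-methylphenol (creosol)
Product: 10 2-hydroxy-3-methoxy-5-methylbenzaldehyde
Conditions: MgCl2, Et3N, (CH2O)n, MeCN, reflux; aq HCl
Reagents that add atoms: paraformaldehyde (formaldehyde), C=O
Why: Magnesium-mediated ortho-formylation (Casnati–Skattebøl) can only go to the single free ortho position, the para position being blocked by the methyl group.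

**Step 8**
Reactants: 10 2-hydroxy-3-methoxy-5-methylbenzaldehyde
Product: 11 2,3-dihydroxy-5-methylbenzaldehyde
Conditions: AlCl3, pyridine, CH2Cl2, reflux; aq HCl
Reagents that add atoms: none
Why: Chelation-assisted demethylation of a guaiacol ether, in which the aluminium phenoxide activates the neighbouring methoxy group for methyl transfer to pyridine.

**Step 9**
Reactants: 11 2,3-dihydroxy-5-methylbenzaldehyde
Product: 12 3-(allyloxy)-2-hydroxy-5-methylbenzaldehyde
Conditions: NaH (2.2 equiv), DMSO, rt; allyl bromide (1.0 equiv), rt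
Reagents that add atoms: allyl bromide, C=CCBr
Why: Williamson etherification of the dianion, in which the C3 phenoxide, neither conjugated with nor chelated to the formyl group, is the more nucleophilic oxygen and should take the single equivalent of halide.

**Step 10**
Reactants: 12 3-(allyloxy)-2-hydroxy-5-methylbenzaldehyde; 13 trichloroethylene
Product: 14 3-(allyloxy)-2-[(E)-1,2-dichlorovinyloxy]-5-methylbenzaldehyde
Conditions: K2CO3, DMF, 70 °C
Reagents that add atoms: none
Why: Carbonate eliminates HCl from 13 to dichloroacetylene, to which the phenoxide adds in anti fashion to give the (E)-dichlorovinyl ether; the allyl group on the neighbouring oxygen cannot migrate.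

**Step 11**
Reactants: 14 3-(allyloxy)-2-[(E)-1,2-dichlorovinyloxy]-5-methylbenzaldehyde
Product: 15 {3-(allyloxy)-2-[(E)-1,2-dichlorovinyloxy]-5-methylphenyl}methanol
Conditions: NaBH4, MeOH/THF, 0 °C
Reagents that add atoms: none
Why: Borohydride reduction of the aldehyde; the dichlorovinyl and allyl ethers are inert to it.

**Step 12**
Reactants: 15 {3-(allyloxy)-2-[(E)-1,2-dichlorovinyloxy]-5-methylphenyl}methanol
Product: 16 TBS ether of 15
Conditions: TBSCl, imidazole, DMF, rt
Reagents that add atoms: tert-butyldimethylsilyl chloride, CC(C)(C)[Si](C)(C)Cl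
Why: Standard silylation of the only hydroxyl group, a primary benzylic alcohol.

**Step 13**
Reactants: 16 TBS ether of 15
Product: 19 3-(ArB-oxy)prop-2-yn-1-ol, via chloroalkyne 17 (not isolated), via lithium acetylide 18 (not isolated)
Conditions: n-BuLi (2.3 equiv), THF, −78 → −40 °C; (CH2O)n, −40 °C → rt; aq NH4Cl
Reagents that add atoms: paraformaldehyde (formaldehyde), C=O
Why: Deprotonation and loss of LiCl give chloroalkyne 17, chlorine–lithium exchange gives acetylide 18, and this adds to formaldehyde (acetylide addition to a carbonyl group); at these temperatures the silyl and allyl ethers should not be attacked.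

**Step 14**
Reactants: 19 3-(ArB-oxy)prop-2-yn-1-ol
Product: 20 ArB 3-(4-methoxybenzyloxy)prop-1-ynyl ether
Conditions: NaH, PMBCl, Bu4NI (cat.), THF/DMF, 0 °C → rt
Reagents that add atoms: 4-methoxybenzyl chloride, COc1ccc(CCl)cc1
Why: Williamson etherification under basic conditions, which an acid-sensitive ynol ether tolerates.

## Key step

**Step 15**
Reactants: 8 (3E,5S)-5-(tert-butyldimethylsilyloxy)-1-diazo-7-methyl-7-(triethylsilyloxy)oct-3-en-2-one; 20 ArB 3-(4-methoxybenzyloxy)prop-1-ynyl ether
Product: 25 ring A phenol (C1 CH2OPMB; C2 OH; C3 SC; C6 O-ArB), via vinylketene 21 (not isolated), via vinylcyclobutenone 22 (not isolated), via dienylketene 23 (not isolated), via cyclohexadienone 24 (not isolated)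
Conditions: 8 (1.3 equiv), 20 (1.0 equiv), hν (365 nm LEDs), degassed ClCH2CH2Cl (0.3 M), rt; then 80 °C
Reagents that add atoms: none
Why: Excitation of the diazo ketone alone releases N2 with 1,2-shift of the alkenyl group (Wolff rearrangement, new bond C4–C5) and delivers vinylketene 21; the electron-rich alkyne carbon of 20 that bears the CH2OPMB group then bonds to the ketene carbonyl carbon while the aryloxy carbon bonds to the ketene α-carbon ([2+2] cycloaddition, bonds C2–C1 and C5–C6), giving 4-vinylcyclobutenone 22. On heating, 22 opens reversibly by 4π electrocyclic cleavage to dienylketene 23, which closes ring A by a thermal disrotatory 6π electrocyclization (bond C2–C3) to dienone 24 and tautomerizes to phenol 25; this is the Danheiser benzannulation in its photochemical form, established for alkoxy and siloxy alkynes. No stereocentre is created, since the sp3 centres of 22 and 24 disappear on aromatization, and the silyloxy-bearing carbon, which lies outside every reacting π system, keeps its S configuration. The step needs regiocontrol, which the polarization of the ynol ether secures by placing the carbinol-bearing carbon between the two oxygens and the aryloxy carbon at C6. It also needs selective excitation, which the 365 nm light secures because the aryl ethers, the PMB group and the allyl ether do not absorb there. The lower nucleophilicity of an aryloxy alkyne is met by high concentration and an excess of 8, and an aryl ynol ether cannot fragment by the retro-ene path that alkyl ynol ethers follow at 80 °C.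

## Endgame

**Step 16**
Reactants: 25 ring A phenol (C1 CH2OPMB; C2 OH; C3 SC; C6 O-ArB)
Product: 26 C2 methyl ether of 25
Conditions: MeI, Cs2CO3, DMF, rt → 40 °C
Reagents that add atoms: iodomethane, CI
Why: Williamson methylation of the only free phenol; the cesium phenoxide copes with the two ortho substituents and no aryl silyl ether is present to be lost.

**Step 17**
Reactants: 26 C2 methyl ether of 25
Product: 27 ring A benzylic alcohol (C1 CH2OH; C2 OMe; C3 SC; C6 O-ArB)
Conditions: DDQ, CH2Cl2/pH 7 buffer, 0 °C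
Reagents that add atoms: none
Why: Oxidative cleavage of the PMB ether by hydride abstraction at the most electron-rich benzylic position; the silylated benzylic positions and the allyl ether are harder to oxidize, and abstraction at the ring A methylene would only lead to 28, the next intermediate.

**Step 18**
Reactants: 27 ring A benzylic alcohol (C1 CH2OH; C2 OMe; C3 SC; C6 O-ArB)
Product: 28 ring A aldehyde (C1 CHO; C2 OMe; C3 SC; C6 O-ArB)
Conditions: Dess–Martin periodinane, NaHCO3, CH2Cl2, 0 °C → rt
Reagents that add atoms: none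
Why: Dess–Martin oxidation of the only free hydroxyl; every other alcohol is silylated and no free phenol is present.

**Step 19**
Reactants: 28 ring A aldehyde (C1 CHO; C2 OMe; C3 SC; C6 O-ArB)
Product: 29 ring A carboxylic acid (C1 CO2H; C2 OMe; C3 SC; C6 O-ArB)
Conditions: NaClO2, NaH2PO4, 2-methyl-2-butene, t-BuOH/H2O, 0 °C → rt
Reagents that add atoms: sodium chlorite, [Na+].[O-]Cl=O
Why: Pinnick oxidation, in which the excess alkene scavenges hypochlorous acid and so protects the electron-rich rings and the allyl ether; loss of the tertiary TES group at this pH would be harmless.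

**Step 20**
Reactants: 29 ring A carboxylic acid (C1 CO2H; C2 OMe; C3 SC; C6 O-ArB)
Product: 30 acid with free B2 phenol
Conditions: Pd(PPh3)4 (5 mol %), morpholine, THF, rt
Reagents that add atoms: none
Why: Zerovalent palladium ionizes the aryl allyl ether to a π-allyl complex that morpholine intercepts (Tsuji–Trost deallylation); silyl ethers, diaryl ether and acid are untouched.

**Step 21**
Reactants: 30 acid with free B2 phenol
Product: 31 target acid CNP0452050.2
Conditions: HF·pyridine, pyridine, THF, 0 °C → rt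
Reagents that add atoms: none
Why: Fluoride-driven desilylation removes both TBS ethers and the TES ether; pyridine-buffered HF is mild enough for the electron-rich benzylic carbinol and the stereocentre is not involved.

## Compound list

1 | (S)-3-hydroxy-γ-butyrolactone [(4S)-4-hydroxyoxolan-2-one] | O=C1C[C@H](O)CO1 | starting material
2 | (S)-3-(tert-butyldimethylsilyloxy)-γ-butyrolactone | O=C1C[C@H](O[Si](C)(C)C(C)(C)C)CO1 | intermediate
3 | (2S)-2-(tert-butyldimethylsilyloxy)-4-methylpentane-1,4-diol | OC[C@@H](O[Si](C)(C)C(C)(C)C)CC(C)(C)O | intermediate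
4 | (2S)-2-(tert-butyldimethylsilyloxy)-4-methyl-1,4-bis(triethylsilyloxy)pentane | CC[Si](CC)(CC)OC[C@@H](O[Si](C)(C)C(C)(C)C)CC(C)(C)O[Si](CC)(CC)CC | intermediate
5 | (2S)-2-(tert-butyldimethylsilyloxy)-4-methyl-4-(triethylsilyloxy)pentanal | O=C[C@@H](O[Si](C)(C)C(C)(C)C)CC(C)(C)O[Si](CC)(CC)CC | intermediate
6 | (3E,5S)-5-(tert-butyldimethylsilyloxy)-7-methyl-7-(triethylsilyloxy)oct-3-en-2-one | CC(=O)/C=C/[C@@H](O[Si](C)(C)C(C)(C)C)CC(C)(C)O[Si](CC)(CC)CC | intermediate
7 | (5E,7S)-7-(tert-butyldimethylsilyloxy)-1,1,1-trifluoro-9-methyl-9-(triethylsilyloxy)dec-5-ene-2,4-dione | O=C(CC(=O)/C=C/[C@@H](O[Si](C)(C)C(C)(C)C)CC(C)(C)O[Si](CC)(CC)CC)C(F)(F)F | intermediate (not isolated)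
8 | (3E,5S)-5-(tert-butyldimethylsilyloxy)-1-diazo-7-methyl-7-(triethylsilyloxy)oct-3-en-2-one | [N-]=[N+]=CC(=O)/C=C/[C@@H](O[Si](C)(C)C(C)(C)C)CC(C)(C)O[Si](CC)(CC)CC | intermediate
9 | 2-methoxy-4-methylphenol (creosol) | COc1cc(C)ccc1O | starting material
10 | 2-hydroxy-3-methoxy-5-methylbenzaldehyde | COc1cc(C)cc(C=O)c1O | intermediate
11 | 2,3-dihydroxy-5-methylbenzaldehyde | Oc1cc(C)cc(C=O)c1O | intermediate
12 | 3-(allyloxy)-2-hydroxy-5-methylbenzaldehyde | C=CCOc1cc(C)cc(C=O)c1O | intermediate
13 | trichloroethylene | ClC=C(Cl)Cl | starting material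
14 | 3-(allyloxy)-2-[(E)-1,2-dichlorovinyloxy]-5-methylbenzaldehyde | C=CCOc1cc(C)cc(C=O)c1O/C(Cl)=C\Cl | intermediate
15 | {3-(allyloxy)-2-[(E)-1,2-dichlorovinyloxy]-5-methylphenyl}methanol | C=CCOc1cc(C)cc(CO)c1O/C(Cl)=C\Cl | intermediate
16 | TBS ether of 15: 1-(allyloxy)-2-[(E)-1,2-dichlorovinyloxy]-5-methyl-3-[(tert-butyldimethylsilyloxy)methyl]benzene | C=CCOc1cc(C)cc(CO[Si](C)(C)C(C)(C)C)c1O/C(Cl)=C\Cl | intermediate
17 | ArB chloroethynyl ether | C=CCOc1cc(C)cc(CO[Si](C)(C)C(C)(C)C)c1OC#CCl | intermediate (not isolated)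
18 | lithium (ArB-oxy)acetylide | C=CCOc1cc(C)cc(CO[Si](C)(C)C(C)(C)C)c1OC#C[Li] | intermediate (not isolated)
19 | 3-{2-(allyloxy)-6-[(tert-butyldimethylsilyloxy)methyl]-4-methylphenoxy}prop-2-yn-1-ol | C=CCOc1cc(C)cc(CO[Si](C)(C)C(C)(C)C)c1OC#CCO | intermediate
20 | ArB 3-(4-methoxybenzyloxy)prop-1-ynyl ether | C=CCOc1cc(C)cc(CO[Si](C)(C)C(C)(C)C)c1OC#CCOCc1ccc(OC)cc1 | intermediate
21 | (3E,5S)-vinylketene: 5-(TBS-oxy)-7-methyl-7-(TES-oxy)octa-1,3-dien-1-one | O=C=C/C=C/[C@@H](O[Si](C)(C)C(C)(C)C)CC(C)(C)O[Si](CC)(CC)CC | intermediate (not isolated)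
22 | 4-vinylcyclobut-2-enone: C2 CH2OPMB; C3 O-ArB; C4 (E)-alkenyl chain ending in the S carbinol; C4 unassigned | O=C1C(COCc2ccc(OC)cc2)=C(Oc2c(OCC=C)cc(C)cc2CO[Si](C)(C)C(C)(C)C)C1/C=C/[C@@H](O[Si](C)(C)C(C)(C)C)CC(C)(C)O[Si](CC)(CC)CC | intermediate (not isolated)
23 | dienylketene: O=C=C(CH2OPMB)–C(O-ArB)=CH–CH=CH–SC carbon, central double bond cis, terminal double bond E | O=C=C(COCc1ccc(OC)cc1)/C(Oc1c(OCC=C)cc(C)cc1CO[Si](C)(C)C(C)(C)C)=C\C=C\[C@@H](O[Si](C)(C)C(C)(C)C)CC(C)(C)O[Si](CC)(CC)CC | intermediate (not isolated)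
24 | cyclohexa-2,4-dienone: C2 CH2OPMB; C3 O-ArB; C6 SC; C6 unassigned | O=C1C(COCc2ccc(OC)cc2)=C(Oc2c(OCC=C)cc(C)cc2CO[Si](C)(C)C(C)(C)C)C=CC1[C@@H](O[Si](C)(C)C(C)(C)C)CC(C)(C)O[Si](CC)(CC)CC | intermediate (not isolated)
25 | ring A phenol: C1 CH2OPMB; C2 OH; C3 SC (S); C6 O-ArB | Oc1c([C@@H](O[Si](C)(C)C(C)(C)C)CC(C)(C)O[Si](CC)(CC)CC)ccc(Oc2c(OCC=C)cc(C)cc2CO[Si](C)(C)C(C)(C)C)c1COCc1ccc(OC)cc1 | intermediate
26 | C2 methyl ether: C1 CH2OPMB; C2 OMe; C3 SC (S); C6 O-ArB | COc1c([C@@H](O[Si](C)(C)C(C)(C)C)CC(C)(C)O[Si](CC)(CC)CC)ccc(Oc2c(OCC=C)cc(C)cc2CO[Si](C)(C)C(C)(C)C)c1COCc1ccc(OC)cc1 | intermediate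
27 | benzylic alcohol: C1 CH2OH; C2 OMe; C3 SC (S); C6 O-ArB | COc1c([C@@H](O[Si](C)(C)C(C)(C)C)CC(C)(C)O[Si](CC)(CC)CC)ccc(Oc2c(OCC=C)cc(C)cc2CO[Si](C)(C)C(C)(C)C)c1CO | intermediate
28 | aldehyde: C1 CHO; C2 OMe; C3 SC (S); C6 O-ArB | COc1c([C@@H](O[Si](C)(C)C(C)(C)C)CC(C)(C)O[Si](CC)(CC)CC)ccc(Oc2c(OCC=C)cc(C)cc2CO[Si](C)(C)C(C)(C)C)c1C=O | intermediate
29 | acid: C1 CO2H; C2 OMe; C3 SC (S); C6 O-ArB | COc1c([C@@H](O[Si](C)(C)C(C)(C)C)CC(C)(C)O[Si](CC)(CC)CC)ccc(Oc2c(OCC=C)cc(C)cc2CO[Si](C)(C)C(C)(C)C)c1C(=O)O | intermediate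
30 | acid with free B2 phenol: as 29 but B2 OH | COc1c([C@@H](O[Si](C)(C)C(C)(C)C)CC(C)(C)O[Si](CC)(CC)CC)ccc(Oc2c(O)cc(C)cc2CO[Si](C)(C)C(C)(C)C)c1C(=O)O | intermediate
31 | CNP0452050.2: 3-[(1S)-1,3-dihydroxy-3-methylbutyl]-6-[2-hydroxy-6-(hydroxymethyl)-4-methylphenoxy]-2-methoxybenzoic acid | COc1c([C@@H](O)CC(C)(C)O)ccc(Oc2c(O)cc(C)cc2CO)c1C(=O)O | target

## Count

Total steps: 21 (fragment 1: steps 1–6; fragment 2: steps 7–14; key step 15; endgame: steps 16–21).
Longest linear sequence: 15 steps (9 → 31, steps 7–21).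

## Steps most likely to fail, with fallbacks

**Step 15.** Capture of vinylketene 21 by the weakly nucleophilic aryloxy alkyne may be slower than ketene dimerization and acylation of the product phenol. The fallback keeps the benzannulation but uses the best-behaved ketenophile class and forms the diaryl ether afterwards by SNAr. It sets out from 8 and returns at 26.
- Propargyl alcohol is etherified (NaH, PMBCl) to 4-methoxybenzyl propargyl ether F1.
- The lithium acetylide of F1 is oxidized to the ynolate (n-BuLi; LiOOt-Bu) and O-silylated (i-Pr3SiOTf) to the triisopropylsilyl ynol ether F2.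
- Diazo enone 8 and F2, under the conditions of step 15, should give the resorcinol monosilyl ether F3 (C2 OH; C6 OSi(i-Pr)3; C1 CH2OPMB; C3 SC).
- Methylation as in step 16 gives the methyl ether F4.
- Bu4NF (1 equiv, THF, 0 °C), which cleaves aryl silyl ethers much faster than alkyl ones, frees the C6 phenol F5.
- Ring B is supplied as an electrophile. Commercial 2-fluoro-5-methylphenol is allylated (allyl bromide, K2CO3) to the allyl ether F6. This is lithiated next to fluorine (lithium 2,2,6,6-tetramethylpiperidide, THF, −78 °C) and formylated with DMF to 3-(allyloxy)-2-fluoro-5-methylbenzaldehyde F7.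
- F5 and F7 (Cs2CO3, DMF, 70 °C) should give the diaryl ether aldehyde F8 by substitution ortho to the formyl group.
- NaBH4 gives the benzylic alcohol F9, and silylation (TBSCl, imidazole) returns to 26.

**Step 13.** Capture of acetylide 18 by polymeric formaldehyde may be sluggish, and the free aryloxy propargylic alcohol may hydrate or rearrange under traces of acid during isolation. The fallback sets out from 16 and returns at 20. Acetylide 18 is generated as before and C-alkylated with 4-methoxybenzyl chloromethyl ether (freshly made from 4-methoxybenzyl methylthiomethyl ether and SO2Cl2; THF, −78 → 0 °C). This soluble, far more reactive one-carbon electrophile brings the PMB group with it, so 20 forms directly. Alcohol 19 and step 14 are bypassed and no new compound arises (entry F0).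

**Step 2.** The silyl group may migrate from the secondary oxygen to the neighbouring primary alkoxide formed on lactone opening, and silanolate may be lost by β-elimination from the enolized lactone. The fallback sets out from 1 and returns at 3, so that no silyl ether ever faces an alkoxide.
- Unprotected lactone 1 is treated with excess MeMgBr (THF, 0 °C → rt) to give (S)-4-methylpentane-1,2,4-triol F10.
- TBSCl (2.2 equiv) and imidazole silylate only the primary and secondary hydroxyls, giving the bis-silyl ether F11.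
- Pyridine-buffered HF·pyridine (THF, 0 °C) removes the primary silyl group selectively and returns diol 3.

## Further compounds

F1 | step 15 | 4-methoxybenzyl propargyl ether | C#CCOCc1ccc(OC)cc1
F2 | step 15 | triisopropyl{3-[(4-methoxybenzyl)oxy]prop-1-ynyloxy}silane | COc1ccc(COCC#CO[Si](C(C)C)(C(C)C)C(C)C)cc1
F3 | step 15 | ring A phenol: C1 CH2OPMB; C2 OH; C3 SC (S); C6 OSi(i-Pr)3 | Oc1c([C@@H](O[Si](C)(C)C(C)(C)C)CC(C)(C)O[Si](CC)(CC)CC)ccc(O[Si](C(C)C)(C(C)C)C(C)C)c1COCc1ccc(OC)cc1
F4 | step 15 | C2 methyl ether of F3 | COc1c([C@@H](O[Si](C)(C)C(C)(C)C)CC(C)(C)O[Si](CC)(CC)CC)ccc(O[Si](C(C)C)(C(C)C)C(C)C)c1COCc1ccc(OC)cc1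
F5 | step 15 | C6 phenol: C1 CH2OPMB; C2 OMe; C3 SC (S); C6 OH | COc1c([C@@H](O[Si](C)(C)C(C)(C)C)CC(C)(C)O[Si](CC)(CC)CC)ccc(O)c1COCc1ccc(OC)cc1
F6 | step 15 | 2-(allyloxy)-1-fluoro-4-methylbenzene | C=CCOc1cc(C)ccc1F
F7 | step 15 | 3-(allyloxy)-2-fluoro-5-methylbenzaldehyde | C=CCOc1cc(C)cc(C=O)c1F
F8 | step 15 | diaryl ether aldehyde: as 26 but B6 CHO | COc1c([C@@H](O[Si](C)(C)C(C)(C)C)CC(C)(C)O[Si](CC)(CC)CC)ccc(Oc2c(OCC=C)cc(C)cc2C=O)c1COCc1ccc(OC)cc1
F9 | step 15 | diaryl ether alcohol: as 26 but B6 CH2OH | COc1c([C@@H](O[Si](C)(C)C(C)(C)C)CC(C)(C)O[Si](CC)(CC)CC)ccc(Oc2c(OCC=C)cc(C)cc2CO)c1COCc1ccc(OC)cc1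
F0 | step 13 | none | none
F10 | step 2 | (S)-4-methylpentane-1,2,4-triol | OC[C@@H](O)CC(C)(C)O
F11 | step 2 | (4S)-4,5-bis(tert-butyldimethylsilyloxy)-2-methylpentan-2-ol | CC(C)(C)[Si](C)(C)OC[C@@H](O[Si](C)(C)C(C)(C)C)CC(C)(C)O
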